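A clean passage of G to X could not give the theta run: at 4.00 d, G and X summed to 60.0 %, and each reading was good to 1.5 percentage points.

| setting | theta | green | ochre | red | teal |
|---|---|---|---|---|---|
| G | 0.022 M | 0.020 M | 0.040 M | 0.060 M | 0.080 M |
| L | 5 mM (held) | 5.0 mM (held) | 5.0 mM (held) | 5.0 mM (held) | 5.0 mM (held) |
| remark | run made earlier |  |  |  |  |
| time |  | 20 d | 20 d | 20 d | 20 d |

theta run (percent of the G charged)

| time / d | X / % | G / % |
|---|---|---|
| 0.625 | 3 | 82 |
| 1.25 | 9 | 61 |
| 1.67 | 17 | 50 |
| 2.50 | 28 | 32 |
| 3.00 | 37 | 27 |
| 4.00 | 47 | 13 |

(standard deviation of a reading: 1.5 percentage points)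

- at the start none of L is in solution

1. the flasks by amount of X, in percent of the G charged, highest first, at 20 d (green / ochre / red / teal)
2. the amount of X, in percent of the G charged of the flask you put first, at 20 d
3. the amount of X, in percent of the G charged of the flask you put last, at 20 d

I read the gap of 40.0 % in theta as two things: stock on its way to X, and X lost by meeting G, such a pair counting twice in the percentages. The readings could not separate them, so I took half of the gap as lost and let the rest of theta divide as it had divided so far:

end yield of X in theta = 47 % / (47 % + 20.0 %) = 70.1 %

Then I solved both ends. With a small charge c_G, I supposed that X and G meet little, so that the yield of X tends to full. With a large charge, I supposed that X is made at the pace of the gas supply and lost faster the more G stands, so that c_X levels off as the charge grows. I joined the two ends: the inverse square of the final c_X is the sum of the inverse squares of c_G and of the ceiling. Theta then gave this ceiling, which is my estimate and not a bound: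

ceiling of X, c_X,top = 21.7 mM

Green, at 0.020 M, looks nearly the same as theta at 0.022 M, and both charges lie close to the ceiling, so I expected green to end near my figure for theta, at 73.5 %. Teal's charge is well above the ceiling, so I reckoned 26.1 % for teal.

The forecast gave green > ochre > red > teal, with 100 % first and 98 % last: “all flasks approach completion”.

The flasks stood at green > ochre > red > teal, with 70.5 % in green and 30.0 % in teal.

    G + E ⇌ D (K = 372 /M, k = 0.357 /M/min)
    D → X (k = 4.44 × 10⁻⁴ /min)
    G + X → Z (k = 0.0119 /M/min)
    L ⇌ E, rate k4*(csat - [E]) (kL = 0.00153 /min)

Teal held 70.0 % as Z at 20.0 d, each Z holding two of the G charged. The flask with 0.032 M of G, otherwise like teal, tests the same ceiling: 21.7 mM gives it 56.1 %, and it held 57.7 % as X.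

(The earlier runs and the new flask are calculated from invented constants, and the scatter is random.)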